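**Plan**

- Numbering (lignan convention): ring A (4-hydroxy-3-methoxyphenyl)–C7H2–C8H(–C9H2–O–); lactone carbonyl C9'; α-carbon C8'; C7'H2–ring B (2,4-dihydroxy-3-methoxyphenyl). The target is the (8R,8'R) trans lactone, i.e. (3R,4R).
- Retrosynthesis: the three phenol protecting groups, the C7'=C8' unsaturation and the C8' configuration lead back to a tribenzyl (E)-arylmethylidene lactone. Both bonds to the carbonyl carbon (C9'–O and C9'–C8') are then cut, leaving CO and a homopropargylic alcohol. Next come the alkyne–ring B bond (C7'–C1'), the alkyne carbon C7' (aldehyde homologation) and the C8 centre (prochiral 1,3-diol from O-benzylvanillin and diethyl malonate).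
- Enabling feature: in the five-membered lactone, C9' lies between the ring oxygen (carried by C9 on the stereocentre C8) and C8'. A hydroxyl on C9 and an alkyne beginning at C8' can therefore be bridged by one molecule of CO.
- Forward: malonate chain on ring A, prochiral diol, enzymatic monoacetate, terminal alkyne, Sonogashira coupling to ring B, carbonylative closure of the lactone (the only ring formed), hydrogenation with debenzylation, epimerisation.
- Stereochemistry: C8 (R) is set by lipase desymmetrisation and not touched afterwards. C8' (R) is set in the last step by base equilibration to the trans lactone under control of C8.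

Key step: step 12

Assumption: Burkholderia cepacia lipase is taken to acetylate the pro-R hydroxymethyl arm of the 2-arylmethyl-1,3-propanediol, as is usual for this enzyme with such diols, so that step 4 delivers the (R)-monoacetate.

**Route**

Step 1
Reactants: 1 4-(benzyloxy)-3-methoxybenzaldehyde (O-benzylvanillin, commercial); 2 diethyl malonate
Product: 3 diethyl 2-[4-(benzyloxy)-3-methoxybenzylidene]malonate
Conditions: piperidine (cat.), AcOH (cat.), toluene, reflux, Dean–Stark trap
Reagents that add atoms: none
Why: Knoevenagel condensation of a non-enolisable aromatic aldehyde with the doubly activated methylene of the malonate, driven to completion by azeotropic removal of water.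

Step 2
Reactants: 3 diethyl 2-[4-(benzyloxy)-3-methoxybenzylidene]malonate
Product: 4 diethyl 2-[4-(benzyloxy)-3-methoxybenzyl]malonate
Conditions: NaBH4, EtOH, 0 °C
Reagents that add atoms: none
Why: The arylidene malonate is a doubly activated Michael acceptor, so NaBH4 should deliver hydride in a conjugate reduction at 0 °C without touching the esters or the aryl benzyl ether, which a catalytic hydrogenation would not spare.

Step 3
Reactants: 4 diethyl 2-[4-(benzyloxy)-3-methoxybenzyl]malonate
Product: 5 2-[4-(benzyloxy)-3-methoxybenzyl]propane-1,3-diol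
Conditions: LiAlH4, THF, 0 °C to rt
Reagents that add atoms: none
Why: Hydride reduction of both ester groups to primary alcohols is standard for malonates and leaves the aryl ethers intact; the diol is prochiral, so no stereocentre exists yet.

Step 4
Reactants: 5 2-[4-(benzyloxy)-3-methoxybenzyl]propane-1,3-diol
Product: 6 (R)-2-[4-(benzyloxy)-3-methoxybenzyl]-3-hydroxypropyl acetate
Conditions: Burkholderia cepacia lipase (immobilised), vinyl acetate, i-Pr2O, 30 °C
Reagents that add atoms: vinyl acetate, CC(=O)OC=C
Why: Enzymatic desymmetrisation by irreversible transesterification is well established for 2-arylmethyl-1,3-propanediols; the enzyme's preference for one enantiotopic hydroxymethyl arm sets C8 as (R), and slight over-acylation to the diacetate should consume mainly the minor enantiomer of the monoacetate.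

Step 5
Reactants: 6 (R)-2-[4-(benzyloxy)-3-methoxybenzyl]-3-hydroxypropyl acetate
Product: 7 (S)-2-[4-(benzyloxy)-3-methoxybenzyl]-3-oxopropyl acetate (used crude at once)
Conditions: TEMPO (cat.), PhI(OAc)2, CH2Cl2, rt
Reagents that add atoms: none
Why: The TEMPO-catalysed oxidation with PhI(OAc)2 converts a primary alcohol to the aldehyde under base-free, weakly acidic conditions, which should spare both the α-stereocentre and the β-acetate that a basic oxidation would endanger.

Step 6
Reactants: 7 (S)-2-[4-(benzyloxy)-3-methoxybenzyl]-3-oxopropyl acetate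
Product: 8 (R)-2-[4-(benzyloxy)-3-methoxybenzyl]-4,4-dibromobut-3-en-1-yl acetate
Conditions: CBr4, PPh3, Zn, CH2Cl2, rt (ylide preformed); then 7, 0 °C
Reagents that add atoms: carbon tetrabromide, BrC(Br)(Br)Br
Why: The Ramirez dibromo-olefination (first stage of the Corey–Fuchs sequence) uses a non-basic phosphorus ylide, so the enolisable β-acetoxy aldehyde should be homologated without epimerisation or loss of acetate, which a base-mediated diazophosphonate alkynylation could not guarantee.

Step 7
Reactants: 8 (R)-2-[4-(benzyloxy)-3-methoxybenzyl]-4,4-dibromobut-3-en-1-yl acetate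
Product: 9 (R)-2-[4-(benzyloxy)-3-methoxybenzyl]-4,4-dibromobut-3-en-1-ol
Conditions: K2CO3 (cat.), MeOH, rt
Reagents that add atoms: none
Why: Base-catalysed transesterification with methanol removes the acetate, while the 1,1-dibromoalkene is inert to carbonate at room temperature and the stereocentre is no longer α to a carbonyl.

Step 8
Reactants: 9 (R)-2-[4-(benzyloxy)-3-methoxybenzyl]-4,4-dibromobut-3-en-1-ol
Product: 11 (R)-2-[4-(benzyloxy)-3-methoxybenzyl]but-3-yn-1-ol, via dilithium alkoxide acetylide 10 (not isolated)
Conditions: n-BuLi (3.2 equiv), THF, −78 °C; then H2O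
Reagents that add atoms: none
Why: In the second stage of the Corey–Fuchs sequence, bromine–lithium exchange, Fritsch–Buttenberg–Wiechell rearrangement and deprotonation give the lithium acetylide after one equivalent of n-BuLi has been spent on the hydroxyl; at −78 °C the aryl benzyl ether and the non-acidic propargylic stereocentre should be untouched.

Step 9
Reactants: 12 2-methoxybenzene-1,3-diol (2-methoxyresorcinol)
Product: 13 1,3-bis(benzyloxy)-2-methoxybenzene
Conditions: BnBr, K2CO3, DMF, 60 °C
Reagents that add atoms: benzyl bromide, BrCc1ccccc1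
Why: Williamson etherification of both phenols with a reactive benzylic bromide under carbonate base is routine.

Step 10
Reactants: 13 1,3-bis(benzyloxy)-2-methoxybenzene
Product: 14 1,3-bis(benzyloxy)-4-iodo-2-methoxybenzene
Conditions: NIS, CF3CO2H (cat.), MeCN, 0 °C to rt
Reagents that add atoms: N-iodosuccinimide, O=C1CCC(=O)N1I
Why: Electrophilic aromatic iodination with acid-activated NIS should occur at C4, which is ortho to one benzyloxy group and para to the other, whereas C5 is meta to both; one equivalent of reagent limits the reaction to mono-iodination.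

Step 11
Reactants: 11 (R)-2-[4-(benzyloxy)-3-methoxybenzyl]but-3-yn-1-ol; 14 1,3-bis(benzyloxy)-4-iodo-2-methoxybenzene
Product: 15 (R)-2-[4-(benzyloxy)-3-methoxybenzyl]-4-[2,4-bis(benzyloxy)-3-methoxyphenyl]but-3-yn-1-ol
Conditions: PdCl2(PPh3)2 (cat.), CuI (cat.), Et3N, THF, 50 °C, degassed
Reagents that add atoms: none
Why: Sonogashira coupling (oxidative addition of the aryl iodide to zerovalent palladium formed in situ, transmetalation from the copper acetylide, reductive elimination) tolerates the free primary alcohol; an iodide rather than a bromide is used because the ring is electron-rich and ortho-substituted.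

Step 12
Reactants: 15 (R)-2-[4-(benzyloxy)-3-methoxybenzyl]-4-[2,4-bis(benzyloxy)-3-methoxyphenyl]but-3-yn-1-ol; 16 carbon monoxide
Product: 17 (R,E)-4-[4-(benzyloxy)-3-methoxybenzyl]-3-[2,4-bis(benzyloxy)-3-methoxybenzylidene]dihydrofuran-2(3H)-one
Conditions: CO (8 bar), PdCl2(PPh3)2 (cat.), SnCl2 (cat.), MeCN, 75 °C
Reagents that add atoms: none
Why: Divalent palladium in PdCl2(PPh3)2, made more electrophilic by SnCl2, binds CO and is attacked by the primary hydroxyl to give an alkoxycarbonyl–palladium chloride with loss of HCl; the tethered alkyne then inserts syn into the palladium–acyl bond and the HCl cleaves the resulting vinyl–palladium bond, releasing the lactone and the divalent palladium catalyst without change of oxidation state. The closest known reaction type is the palladium-catalysed cyclocarbonylation of homopropargylic alcohols to α-methylene- and (E)-α-alkylidene-γ-butyrolactones, which is established for internal as well as terminal alkynes. The single ring, the five-membered lactone, closes by a 5-exo-dig acylpalladation in which the acyl carbon C9' bonds to the proximal alkyne carbon C8' and the aryl-bearing carbon C7' stays outside the ring. No stereocentre is created: the syn addition fixes the E geometry (aryl group trans to the carbonyl), and C8, which is not enolisable and lies outside the reacting atoms, is carried through unchanged. The step needs exo rather than 6-endo closure and carbonylation rather than direct addition of the hydroxyl to the alkyne; the first is secured by the two-atom tether, since a syn insertion placing the acyl carbon on C7' would demand a trans double bond inside a six-membered ring, and the second by the CO pressure, which keeps palladium as the alkoxycarbonyl species. The E/Z purity is not critical because the alkene is hydrogenated in the next step.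

Step 13
Reactants: 17 (R,E)-4-[4-(benzyloxy)-3-methoxybenzyl]-3-[2,4-bis(benzyloxy)-3-methoxybenzylidene]dihydrofuran-2(3H)-one
Product: 18 (3S,4R)-3-(2,4-dihydroxy-3-methoxybenzyl)-4-(4-hydroxy-3-methoxybenzyl)dihydrofuran-2(3H)-one
Conditions: H2 (1 atm), 10% Pd/C, EtOAc/MeOH, rt
Reagents that add atoms: none
Why: Heterogeneous hydrogenation over Pd/C should saturate the conjugated exocyclic alkene and hydrogenolyse all three aryl benzyl ethers in one operation; hydrogen is expected to add to the alkene face opposite the C8 benzyl group, which sets C8' mainly as the cis (3S) epimer, and any trans isomer formed is the target itself and is carried along.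

Step 14
Reactants: 18 (3S,4R)-3-(2,4-dihydroxy-3-methoxybenzyl)-4-(4-hydroxy-3-methoxybenzyl)dihydrofuran-2(3H)-one
Product: 19 (3R,4R)-3-(2,4-dihydroxy-3-methoxybenzyl)-4-(4-hydroxy-3-methoxybenzyl)dihydrofuran-2(3H)-one (CNP0352334.1)
Conditions: DBU (excess), MeCN, 70 °C, under argon
Reagents that add atoms: none
Why: Base-mediated epimerisation through the lactone enolate should equilibrate C8' towards the thermodynamically preferred trans arrangement of the two benzyl groups, so that the fixed (R) centre C8 dictates (R) at C8'; the γ-lactone is expected to persist because an aryl ester formed by attack of the ortho-phenol would be higher in energy.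

**Compound list**

1 | 4-(benzyloxy)-3-methoxybenzaldehyde | COc1cc(C=O)ccc1OCc1ccccc1 | starting material
2 | diethyl malonate | CCOC(=O)CC(=O)OCC | starting material
3 | diethyl 2-[4-(benzyloxy)-3-methoxybenzylidene]malonate | CCOC(=O)C(=Cc1ccc(OCc2ccccc2)c(OC)c1)C(=O)OCC | intermediate
4 | diethyl 2-[4-(benzyloxy)-3-methoxybenzyl]malonate | CCOC(=O)C(Cc1ccc(OCc2ccccc2)c(OC)c1)C(=O)OCC | intermediate
5 | 2-[4-(benzyloxy)-3-methoxybenzyl]propane-1,3-diol | COc1cc(CC(CO)CO)ccc1OCc1ccccc1 | intermediate
6 | (R)-2-[4-(benzyloxy)-3-methoxybenzyl]-3-hydroxypropyl acetate | COc1cc(C[C@@H](COC(C)=O)CO)ccc1OCc1ccccc1 | intermediate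
7 | (S)-2-[4-(benzyloxy)-3-methoxybenzyl]-3-oxopropyl acetate | COc1cc(C[C@@H](COC(C)=O)C=O)ccc1OCc1ccccc1 | intermediate
8 | (R)-2-[4-(benzyloxy)-3-methoxybenzyl]-4,4-dibromobut-3-en-1-yl acetate | COc1cc(C[C@@H](COC(C)=O)C=C(Br)Br)ccc1OCc1ccccc1 | intermediate
9 | (R)-2-[4-(benzyloxy)-3-methoxybenzyl]-4,4-dibromobut-3-en-1-ol | COc1cc(C[C@@H](CO)C=C(Br)Br)ccc1OCc1ccccc1 | intermediate
10 | dilithium (R)-2-[4-(benzyloxy)-3-methoxybenzyl]but-3-yn-4-id-1-olate (dilithium alkoxide acetylide) | [Li+].[Li+].COc1cc(C[C@@H](C[O-])C#[C-])ccc1OCc1ccccc1 | intermediate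
11 | (R)-2-[4-(benzyloxy)-3-methoxybenzyl]but-3-yn-1-ol | COc1cc(C[C@@H](CO)C#C)ccc1OCc1ccccc1 | intermediate
12 | 2-methoxybenzene-1,3-diol | COc1c(O)cccc1O | starting material
13 | 1,3-bis(benzyloxy)-2-methoxybenzene | COc1c(OCc2ccccc2)cccc1OCc1ccccc1 | intermediate
14 | 1,3-bis(benzyloxy)-4-iodo-2-methoxybenzene | COc1c(OCc2ccccc2)ccc(I)c1OCc1ccccc1 | intermediate
15 | (R)-2-[4-(benzyloxy)-3-methoxybenzyl]-4-[2,4-bis(benzyloxy)-3-methoxyphenyl]but-3-yn-1-ol | COc1cc(C[C@@H](CO)C#Cc2ccc(OCc3ccccc3)c(OC)c2OCc2ccccc2)ccc1OCc1ccccc1 | intermediate
16 | carbon monoxide | [C-]#[O+] | starting material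
17 | (R,E)-4-[4-(benzyloxy)-3-methoxybenzyl]-3-[2,4-bis(benzyloxy)-3-methoxybenzylidene]dihydrofuran-2(3H)-one | COc1cc(C[C@H]2COC(=O)/C2=C/c2ccc(OCc3ccccc3)c(OC)c2OCc2ccccc2)ccc1OCc1ccccc1 | intermediate
18 | (3S,4R)-3-(2,4-dihydroxy-3-methoxybenzyl)-4-(4-hydroxy-3-methoxybenzyl)dihydrofuran-2(3H)-one | COc1cc(C[C@H]2COC(=O)[C@H]2Cc2ccc(O)c(OC)c2O)ccc1O | intermediate
19 | (3R,4R)-3-(2,4-dihydroxy-3-methoxybenzyl)-4-(4-hydroxy-3-methoxybenzyl)dihydrofuran-2(3H)-one | COc1cc(C[C@H]2COC(=O)[C@@H]2Cc2ccc(O)c(OC)c2O)ccc1O | target

**Step count and risks**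

Total step count: 14. Longest linear sequence: 12 steps (steps 1–8 and 11–14); steps 9 and 10 form the ring B branch that joins at step 11.

Steps most likely to fail:

1. Step 12 (cyclocarbonylation). The alkyne is flanked by a branched carbon and an ortho-substituted, electron-rich arene. Insertion into the alkoxycarbonyl–palladium bond may therefore be slow, so that carbonylation stalls or direct addition of the hydroxyl to the alkyne (cycloisomerisation to a dihydrofuran) takes over. The fallback performs the carbonylative closure before the arene is attached. It sets out from alkynol 11, whose unhindered terminal alkyne belongs to the best-established substrate class. The same PdCl2(PPh3)2/SnCl2/CO system would give the α-methylene lactone (R)-4-[4-(benzyloxy)-3-methoxybenzyl]-3-methylenedihydrofuran-2(3H)-one F1. A Mizoroki–Heck arylation of this lactone with iodide 14 (Pd(OAc)2, KOAc, n-Bu4NBr, DMF, 80 °C) would then come back to the route at benzylidene lactone 17. β-Hydride elimination towards the benzylic hydrogen gives the conjugated exocyclic alkene. Acetate rather than an amine base is chosen to disfavour migration of the double bond into the ring, which would erase C8.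

2. Step 5 (oxidation to the aldehyde, with its use in step 6). Aldehyde 7 has an acidic α-hydrogen at the only stereocentre and a β-acetoxy leaving group. Enolisation during oxidation, handling or olefination would erode the C8 configuration or expel acetate to an α-methylene aldehyde. The fallback passes through an aldehyde whose β-oxygen is a silyl ether, reached by using the enzyme in the hydrolytic direction; it is two steps longer. It sets out from diol 5:
   - Acetylation (Ac2O, pyridine) would give 2-[4-(benzyloxy)-3-methoxybenzyl]propane-1,3-diyl diacetate F2.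
   - Hydrolysis with the same lipase in phosphate buffer should remove the acetate from the arm the enzyme recognises and leave the antipodal monoacetate (S)-2-[4-(benzyloxy)-3-methoxybenzyl]-3-hydroxypropyl acetate F3.
   - Silylation (TBSCl, imidazole, DMF) would give (R)-2-[4-(benzyloxy)-3-methoxybenzyl]-3-[(tert-butyldimethylsilyl)oxy]propyl acetate F4.
   - Methanolysis of the acetate (K2CO3, MeOH) would give (R)-2-[4-(benzyloxy)-3-methoxybenzyl]-3-[(tert-butyldimethylsilyl)oxy]propan-1-ol F5.
   - Oxidation with Dess–Martin periodinane would give (S)-2-[4-(benzyloxy)-3-methoxybenzyl]-3-[(tert-butyldimethylsilyl)oxy]propanal F6, a β-silyloxy aldehyde of the kind that is routinely homologated without loss of configuration.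
   - Ohira–Bestmann alkynylation (dimethyl (1-diazo-2-oxopropyl)phosphonate, K2CO3, MeOH) would give (R)-{[2-(4-(benzyloxy)-3-methoxybenzyl)but-3-yn-1-yl]oxy}(tert-butyl)dimethylsilane F7.
   - Desilylation (n-Bu4NF, THF) would come back to the route at alkynol 11.

3. Step 14 (epimerisation of the free triphenol). With three free phenols the base is consumed as phenoxide and enolisation of the lactone may be slow. The electron-rich phenoxides are also sensitive to air, and cis and trans triphenols are hard to separate, so the equilibration may remain incomplete. The fallback epimerises before the phenols are unveiled, which also keeps the alkene away from Pd/C, where it could migrate towards C8. It sets out from benzylidene lactone 17: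
   - Conjugate reduction that spares benzyl ethers (NaBH4, NiCl2·6H2O, MeOH/THF, 0 °C) would give (4R)-4-[4-(benzyloxy)-3-methoxybenzyl]-3-[2,4-bis(benzyloxy)-3-methoxybenzyl]dihydrofuran-2(3H)-one F8 as a mixture of C8' epimers.
   - DBU in toluene at 80 °C should equilibrate it to the trans lactone (3R,4R)-4-[4-(benzyloxy)-3-methoxybenzyl]-3-[2,4-bis(benzyloxy)-3-methoxybenzyl]dihydrofuran-2(3H)-one F9.
   - Hydrogenolysis (H2, 10% Pd/C, EtOAc/MeOH) would come back to the route at target 19.

**Further compounds**

F1 | step 12 | (R)-4-[4-(benzyloxy)-3-methoxybenzyl]-3-methylenedihydrofuran-2(3H)-one | COc1cc(C[C@H]2COC(=O)C2=C)ccc1OCc1ccccc1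
F2 | step 5 | 2-[4-(benzyloxy)-3-methoxybenzyl]propane-1,3-diyl diacetate | COc1cc(CC(COC(C)=O)COC(C)=O)ccc1OCc1ccccc1
F3 | step 5 | (S)-2-[4-(benzyloxy)-3-methoxybenzyl]-3-hydroxypropyl acetate | COc1cc(C[C@H](COC(C)=O)CO)ccc1OCc1ccccc1
F4 | step 5 | (R)-2-[4-(benzyloxy)-3-methoxybenzyl]-3-[(tert-butyldimethylsilyl)oxy]propyl acetate | COc1cc(C[C@H](COC(C)=O)CO[Si](C)(C)C(C)(C)C)ccc1OCc1ccccc1
F5 | step 5 | (R)-2-[4-(benzyloxy)-3-methoxybenzyl]-3-[(tert-butyldimethylsilyl)oxy]propan-1-ol | COc1cc(C[C@H](CO)CO[Si](C)(C)C(C)(C)C)ccc1OCc1ccccc1
F6 | step 5 | (S)-2-[4-(benzyloxy)-3-methoxybenzyl]-3-[(tert-butyldimethylsilyl)oxy]propanal | COc1cc(C[C@H](C=O)CO[Si](C)(C)C(C)(C)C)ccc1OCc1ccccc1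
F7 | step 5 | (R)-{[2-(4-(benzyloxy)-3-methoxybenzyl)but-3-yn-1-yl]oxy}(tert-butyl)dimethylsilane | COc1cc(C[C@H](C#C)CO[Si](C)(C)C(C)(C)C)ccc1OCc1ccccc1
F8 | step 14 | (4R)-4-[4-(benzyloxy)-3-methoxybenzyl]-3-[2,4-bis(benzyloxy)-3-methoxybenzyl]dihydrofuran-2(3H)-one (mixture of C3 epimers) | COc1cc(C[C@H]2COC(=O)C2Cc2ccc(OCc3ccccc3)c(OC)c2OCc2ccccc2)ccc1OCc1ccccc1
F9 | step 14 | (3R,4R)-4-[4-(benzyloxy)-3-methoxybenzyl]-3-[2,4-bis(benzyloxy)-3-methoxybenzyl]dihydrofuran-2(3H)-one | COc1cc(C[C@H]2COC(=O)[C@@H]2Cc2ccc(OCc3ccccc3)c(OC)c2OCc2ccccc2)ccc1OCc1ccccc1
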